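## Analysis of the target

The target 16 is (R)-1-(2-formyl-3,6-dihydroxy-5-methoxyphenyl)tridecan-2-yl acetate: one benzene ring with five of its six positions substituted, carrying an unbranched thirteen-carbon chain. The ring is numbered C1 (CHO), C2 (side chain), C3 (OH), C4 (OMe), C5 (H), C6 (OH); the chain is C1' (benzylic CH2), C2' (acetoxy carbinol) and C3' to C13' (undecyl). There is a single stereocentre, C2' (R), so only absolute configuration has to be controlled. It lies between two methylene groups (C1' and C3') that differ only at a distance, which makes reagent-controlled reduction of the corresponding ketone unattractive. The sensitive groups are the para-related C3/C6 hydroquinone (air oxidation to the quinone), the aldehyde (which would form a six-membered lactol with a free C2' hydroxyl) and the secondary acetate (base-labile and able to migrate to the C3 phenol). The difficulties are the contiguous substitution C6–C1–C2–C3–C4, the need to tell three ring oxygens apart, and the isolated stereocentre. The route rests on two features. First, C1'–C2' is a two-carbon unit held between the aryl carbon C2 and the undecyl chain with oxygen on C2', that is, a vinyl group whose inner carbon can first carry boron. Second, without its formyl group the ring is a 1-alkyl-2,3,5-trioxygenated benzene whose C1–H is para to the C4 methoxy group, so the aldehyde can be introduced late.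

## Retrosynthetic reasoning

**C3–O and C6–O protection (16 to 14).** The last operation is the release of the two phenols, because the free hydroquinone is the most oxidation-prone form of the molecule and would not survive organometallic, peroxide or Friedel–Crafts steps. In 14 both oxygens are isopropyl ethers. A secondary alkyl aryl ether is cleaved by a boron Lewis acid much faster than the C4 methyl ether, and the conditions are not basic, so the C2' acetate should neither hydrolyse nor migrate. The forward step has to remove two isopropyl groups and nothing else.

**C1–CHO (14 to 12).** The formyl carbon is disconnected next, by a Rieche formylation. In 12 the C1–H is para to the C4 methoxy group and ortho to the C6 isopropoxy group, so it is the position at which an electrophile should enter. Leaving C1 unsubstituted until this point also keeps the carbon that receives the side chain (C2) flanked by only one substituent during the key coupling. The acetate is already present in 12 because an aldehyde next to a free C2' hydroxyl would close to a lactol that could no longer be acetylated at C2'. The forward reaction must distinguish C1 from C5.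

**C2'–O (12 to 11 to 9).** The acetate is taken back to alcohol 11 and the C–O bond to the C–B bond of boronic ester 9. Oxidation of a carbon–boron bond proceeds with retention, so the configuration of 16 is decided entirely by that of 9. This turns an oxygen-bearing stereocentre between two methylene groups into a secondary boronic ester, for which a catalytic enantioselective three-component assembly exists.

**C2–C1' and C2'–C3' (9 to 4, 7 and 6).** Both bonds to the two-carbon unit are cut at once. The unit becomes vinylboronic ester 7, the ring becomes aryl bromide 4 and the chain becomes Grignard reagent 6. The cut divides the molecule into its three natural blocks (arene, two-carbon linker, lipid chain), all of them simple. The stereocentre is created by the catalyst in the step that assembles the skeleton, instead of being imported in a chiral building block. In the forward direction 7 and 6 combine to ate complex 8. A palladium catalyst carrying a chiral ferrocenyl bisphosphine then has to induce migration of the undecyl group from boron to carbon and deliver the aryl group of 4 to the terminal carbon, on one face of the vinyl group, in preference to ordinary cross-coupling.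

**Aryl bromide 4 (to 3 and 1) and Grignard reagent 6 (to 5).** Compound 4 is the bis(isopropyl ether) of hydroquinone 3, whose second hydroxyl group arises by Dakin oxidation of the formyl group of 1. Compound 1 already holds Br, OH and OMe in the 1,2,3-relationship required for C2, C3 and C4, and its aldehyde marks the position of the C6 oxygen, so no regiochemical decision is left on the ring. Compound 6 comes from bromide 5 by Grignard formation.

## Alternatives that were turned down

**Alternative 1:** Michael–Claisen annulation with late aromatization.
- *Disconnection and key step:* the benzene ring is built from acyclic carbon by cutting C1–C2 and C5–C6. Dimethyl malonate A3 would add under methoxide to the β-carbon of (R)-3-(benzyloxy)-6-(tert-butyldimethylsilyloxy)heptadec-3-en-2-one A2. The methyl ketone enolate would then close onto one ester to give the cyclohexanedione ester methyl 5-(benzyloxy)-2-hydroxy-4-oxo-6-[(R)-2-(tert-butyldimethylsilyloxy)tridecyl]cyclohex-1-ene-1-carboxylate A1.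
- *For:* C1 carries its carbon from the outset and every ring oxygen is placed by construction, so no late electrophilic substitution has to choose between C1 and C5. On this point it is stronger than the chosen route. The reagents are cheap.
- *Against:* the C2' stereocentre must be made separately before the key step. In A2 it is a silyloxy group δ to the ketone with acidic γ-hydrogens in between, so methoxide can trigger vinylogous elimination to a dienone and destroy it. The acceptor is β-substituted and α-oxygenated and therefore sluggish. The two ring stereocentres of A1 are made only to be erased. After A1 the sequence still needs dehydrogenation to the arene, selective methylation of the C4 oxygen, adjustment of the ester to the aldehyde, debenzylation and a silyl-to-acetyl exchange in the presence of phenols.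
- *Comparison:* the chosen route reaches the complete skeleton in four steps and sets C2' catalytically. It pays with a formylation whose position is governed by substituent effects and not by connectivity.

**Alternative 2:** Silyloxyfuran and ynal Diels–Alder route.
- *Disconnection and key step:* the ring bonds C2–C3 and C1–C6 are cut. Tert-butyl[(4-methoxyfuran-2-yl)oxy]dimethylsilane A5 would add thermally across the alkyne of (R)-1-oxohexadec-2-yn-5-yl acetate A6. The oxa-bridged adduct would open at the silyloxy-bearing bridgehead and tautomerize to (R)-1-[3-(tert-butyldimethylsilyloxy)-2-formyl-6-hydroxy-5-methoxyphenyl]tridecan-2-yl acetate A4, one desilylation away from the target.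
- *For:* formyl group, acetate and all three oxygens are in place when the ring forms. In convergence and step count it is stronger than the chosen route.
- *Against:* A5 is a vinylogous silyl ketene acetal. With an ynal, Mukaiyama-type addition to the formyl carbon or open-chain conjugate addition are as plausible as cycloaddition. The required orientation joins the furan carbon flanked by the methoxy group to the substituted alkyne carbon, the most hindered pairing. Ynals tolerate heating poorly, and the opening of the bridge could lose the silyl group or deliver the isomeric phenol. The stereocentre of A6 must be imported through a separate multistep sequence.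
- *Comparison:* the whole plan hangs on one thermal step that cannot be steered by a catalyst. The chosen route offers steps of well-defined reaction type, isolable intermediates and a stereocentre made by the catalyst.

**Alternative 3:** Squarate-type cyclobutenone ring expansion.
- *Disconnection and key step:* the ring bond C1–C6 is cut. The precursor is 4-[(5R)-5-(tert-butyldimethylsilyloxy)-1,1-diethoxyhexadec-2-en-3-yl]-4-hydroxy-3-methoxycyclobut-2-en-1-one A8, itself from addition of an alkenyllithium to a methoxycyclobutenedione. On heating, A8 would open to a dienylketene, close by six-electron electrocyclization between the ketene carbon and the alkene terminus, and enolize to 2-(diethoxymethyl)-5-methoxy-3-[(R)-2-(tert-butyldimethylsilyloxy)tridecyl]benzene-1,4-diol A7.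
- *For:* the substitution pattern is fixed by connectivity and the conditions are neutral. On regiochemical certainty it is stronger than the chosen route.
- *Against:* A8 needs a monomethoxy cyclobutenedione that is not a commodity, a trisubstituted alkenyllithium bearing acetal and silyloxy groups whose halide precursor takes several steps and again imports the stereocentre, and a regioselective carbonyl addition. After A7 the silyl ether must be exchanged for the acetate while two phenols are free, which forces extra protection steps, and the acetal must be unmasked on an air-sensitive hydroquinone.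
- *Comparison:* the sequence would be roughly twice as long as the chosen one, which builds the same skeleton from three purchasable blocks and defers only one regiochemical question to a late step.

Key step: step 4

Remark: the MandyPhos ligand is used as whichever antipode delivers the (R)-boronate 9; only the antipode, not the chemistry, depends on this assignment.

## Route

Step 1
Reactants: 1 5-bromovanillin (3-bromo-4-hydroxy-5-methoxybenzaldehyde)
Product: 3 2-bromo-6-methoxybenzene-1,4-diol, via aryl formate 2 (not isolated)
Conditions: 30% aq. H2O2, NaOH, H2O, 0 °C to rt, N2; then HCl to pH 3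
Reagents that add atoms: hydrogen peroxide, OO
Why: Dakin oxidation: hydroperoxide adds to the aldehyde of the para-hydroxybenzaldehyde, the electron-rich aryl group migrates to oxygen and formate 2 is saponified in the same flask. Bromide and methyl ether are untouched, and exclusion of air with acidic work-up should keep the hydroquinone from oxidizing further.

Step 2
Reactants: 3 2-bromo-6-methoxybenzene-1,4-diol
Product: 4 1-bromo-2,5-diisopropoxy-3-methoxybenzene
Conditions: 2-bromopropane, K2CO3, DMF, 60 °C, N2
Reagents that add atoms: 2-bromopropane, CC(C)Br
Why: Double Williamson etherification; a phenol oxygen flanked by bromine and methoxy is known to accept an isopropyl group under these conditions. The isopropyl ethers are inert to boron ate complexes, palladium and alkaline peroxide and can later be removed without touching the methyl ether.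

Step 3
Reactants: 5 1-bromoundecane
Product: 6 undecylmagnesium bromide (THF solution, titrated)
Conditions: Mg turnings, I2 (cat.), THF, rt to 40 °C
Reagents that add atoms: magnesium, [Mg]
Why: Grignard formation from a primary alkyl bromide; slow addition should keep Wurtz coupling low.

Step 4
Reactants: 7 vinylboronic acid pinacol ester (2-ethenyl-4,4,5,5-tetramethyl-1,3,2-dioxaborolane); 6 undecylmagnesium bromide; 4 1-bromo-2,5-diisopropoxy-3-methoxybenzene
Product: 9 (R)-2-[1-(2,5-diisopropoxy-3-methoxyphenyl)tridecan-2-yl]-4,4,5,5-tetramethyl-1,3,2-dioxaborolane, via vinylboron ate complex 8 (not isolated)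
Conditions: 7, then 6 (1.0 equiv to 7), THF, 0 °C to rt; then 4, NaOTf, Pd(OAc)2 (2 mol%), MandyPhos ligand 1,1'-bis[(dimethylamino)(phenyl)methyl]-2,2'-bis[bis(4-methoxy-3,5-dimethylphenyl)phosphino]ferrocene (2.4 mol%, antipode giving R), THF/DMSO, 40 to 60 °C
Reagents that add atoms: none
Why: This is the palladium-catalysed enantioselective conjunctive cross-coupling, a known three-component reaction of Grignard-derived vinylboron ate complexes with aryl halides. Zerovalent palladium, formed in the flask from Pd(OAc)2 and the bisphosphine, inserts into the C–Br bond of 4, and NaOTf removes bromide so that a cationic aryl complex of divalent palladium can bind the vinyl group of 8. Coordination makes the alkene electrophilic and triggers a 1,2-metallate shift in which the undecyl group moves from boron to the boron-bearing carbon anti to palladium, which bonds to the terminal CH2; this forms C2'–C3'. Reductive elimination from the alkyl(aryl)palladium species then forms C2–C1' and returns zerovalent palladium; no ring is closed. The stereocentre C2' is set in the metallate shift by the face of the vinyl group that the chiral ferrocenyl bisphosphine allows palladium to bind, so it is under catalyst control and the ligand antipode is chosen for R. The step needs the metallate shift to outrun direct Suzuki–Miyaura transfer of vinyl or undecyl and β-hydride elimination, which the wide-bite-angle ligand, the four-coordinate boron and a primary unbranched migrating group all favour. On the substrate side 4 has a single ortho substituent because C1 is still C–H, and its ether groups are inert to 8, although its electron-rich ortho-alkoxy character makes oxidative addition slower than for typical partners.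

Step 5
Reactants: 9 (R)-2-[1-(2,5-diisopropoxy-3-methoxyphenyl)tridecan-2-yl]-4,4,5,5-tetramethyl-1,3,2-dioxaborolane
Product: 11 (R)-1-(2,5-diisopropoxy-3-methoxyphenyl)tridecan-2-ol, via borate ester 10 (not isolated)
Conditions: 30% aq. H2O2, 3 M NaOH, THF, 0 °C to rt
Reagents that add atoms: hydrogen peroxide, OO
Why: Oxidation of the C–B bond by hydroperoxide, with 1,2-migration of carbon from boron to oxygen; the migration is stereoretentive, so the configuration at C2' is carried over unchanged. Borate ester 10 is hydrolysed in the flask, and the aryl ethers are stable to alkaline peroxide.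

Step 6
Reactants: 11 (R)-1-(2,5-diisopropoxy-3-methoxyphenyl)tridecan-2-ol
Product: 12 (R)-1-(2,5-diisopropoxy-3-methoxyphenyl)tridecan-2-yl acetate
Conditions: Ac2O, DMAP (cat.), pyridine, rt
Reagents that add atoms: acetic anhydride, CC(=O)OC(C)=O
Why: DMAP-catalysed acylation of the only nucleophilic group present. The acetate has to be in place before C1 is formylated, because a free C2' hydroxyl would add to the aldehyde and give a lactol.

Step 7
Reactants: 12 (R)-1-(2,5-diisopropoxy-3-methoxyphenyl)tridecan-2-yl acetate
Product: 14 (R)-1-(2-formyl-3,6-diisopropoxy-5-methoxyphenyl)tridecan-2-yl acetate, via chloro(methoxy)methyl arene 13 (not isolated)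
Conditions: Cl2CHOCH3, TiCl4, CH2Cl2, −78 to 0 °C; then H2O
Reagents that add atoms: dichloromethyl methyl ether, COC(Cl)Cl; water, O
Why: Rieche formylation, a Friedel–Crafts reaction of the dichloromethyl methyl ether–TiCl4 complex followed by hydrolysis of 13 on work-up. C1 is para to the C4 methoxy group and ortho to the C6 isopropoxy group, the position attacked in 1-alkyl-2,3,5-trialkoxybenzenes, whereas C5 is crowded between two alkoxy groups. Low temperature should limit Lewis-acid cleavage of the isopropyl ethers and leave the acetate intact.

Step 8
Reactants: 14 (R)-1-(2-formyl-3,6-diisopropoxy-5-methoxyphenyl)tridecan-2-yl acetate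
Product: 16 (R)-1-(2-formyl-3,6-dihydroxy-5-methoxyphenyl)tridecan-2-yl acetate, via bis(dichloroboryloxy) arene 15 (not isolated)
Conditions: BCl3 (1 M in CH2Cl2), CH2Cl2, −78 to 0 °C, Ar; then H2O
Reagents that add atoms: none
Why: Lewis-acid dealkylation: BCl3 coordinates the ether oxygen and chloride removes the secondary isopropyl group far faster than a methyl group, and the C6 ether is further activated by chelation to the ortho formyl group. The secondary acetate and the C4 methyl ether are expected to survive at low temperature, and aqueous work-up under argon hydrolyses the boron aryloxides of 15 to the hydroquinone.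

## Compound list

1 | 5-bromovanillin (3-bromo-4-hydroxy-5-methoxybenzaldehyde) | COc1cc(C=O)cc(Br)c1O | starting material
2 | 3-bromo-4-hydroxy-5-methoxyphenyl formate | COc1cc(OC=O)cc(Br)c1O | intermediate
3 | 2-bromo-6-methoxybenzene-1,4-diol | COc1cc(O)cc(Br)c1O | intermediate
4 | 1-bromo-2,5-diisopropoxy-3-methoxybenzene | COc1cc(OC(C)C)cc(Br)c1OC(C)C | intermediate
5 | 1-bromoundecane | CCCCCCCCCCCBr | starting material
6 | undecylmagnesium bromide | CCCCCCCCCCC[Mg]Br | intermediate
7 | vinylboronic acid pinacol ester (2-ethenyl-4,4,5,5-tetramethyl-1,3,2-dioxaborolane) | C=CB1OC(C)(C)C(C)(C)O1 | starting material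
8 | bromomagnesium 2-ethenyl-4,4,5,5-tetramethyl-2-undecyl-1,3,2-dioxaborolan-2-uide (vinylboron ate complex) | CCCCCCCCCCC[B-]1(C=C)OC(C)(C)C(C)(C)O1.[Mg+]Br | intermediate
9 | (R)-2-[1-(2,5-diisopropoxy-3-methoxyphenyl)tridecan-2-yl]-4,4,5,5-tetramethyl-1,3,2-dioxaborolane | CCCCCCCCCCC[C@H](Cc1cc(OC(C)C)cc(OC)c1OC(C)C)B1OC(C)(C)C(C)(C)O1 | intermediate
10 | (R)-2-{[1-(2,5-diisopropoxy-3-methoxyphenyl)tridecan-2-yl]oxy}-4,4,5,5-tetramethyl-1,3,2-dioxaborolane | CCCCCCCCCCC[C@H](Cc1cc(OC(C)C)cc(OC)c1OC(C)C)OB1OC(C)(C)C(C)(C)O1 | intermediate
11 | (R)-1-(2,5-diisopropoxy-3-methoxyphenyl)tridecan-2-ol | CCCCCCCCCCC[C@H](Cc1cc(OC(C)C)cc(OC)c1OC(C)C)O | intermediate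
12 | (R)-1-(2,5-diisopropoxy-3-methoxyphenyl)tridecan-2-yl acetate | CCCCCCCCCCC[C@H](Cc1cc(OC(C)C)cc(OC)c1OC(C)C)OC(C)=O | intermediate
13 | (2R)-1-{2-[chloro(methoxy)methyl]-3,6-diisopropoxy-5-methoxyphenyl}tridecan-2-yl acetate (both epimers at the chloro(methoxy)methyl carbon) | CCCCCCCCCCC[C@H](Cc1c(OC(C)C)c(OC)cc(OC(C)C)c1C(Cl)OC)OC(C)=O | intermediate
14 | (R)-1-(2-formyl-3,6-diisopropoxy-5-methoxyphenyl)tridecan-2-yl acetate | CCCCCCCCCCC[C@H](Cc1c(OC(C)C)c(OC)cc(OC(C)C)c1C=O)OC(C)=O | intermediate
15 | (R)-1-[3,6-bis(dichloroboryloxy)-2-formyl-5-methoxyphenyl]tridecan-2-yl acetate | CCCCCCCCCCC[C@H](Cc1c(OB(Cl)Cl)c(OC)cc(OB(Cl)Cl)c1C=O)OC(C)=O | intermediate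
16 | (R)-1-(2-formyl-3,6-dihydroxy-5-methoxyphenyl)tridecan-2-yl acetate | CCCCCCCCCCC[C@H](Cc1c(O)c(OC)cc(O)c1C=O)OC(C)=O | target

## Step count and risk assessment

Total step count: 8. Longest linear sequence: 7 steps (steps 1, 2, 4, 5, 6, 7, 8 from 1); the Grignard branch (step 3) joins at step 4.

**Step 4 (key step).** Oxidative addition to the electron-rich bromide and reductive elimination next to the ortho isopropoxy group may be slow. The ate complex could then be diverted into direct transfer of vinyl or undecyl without the metallate shift, or into β-hydride elimination, and enantiofacial discrimination may fall with this hindered aryl group.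

Fallback, from 4 back to the route at 11:
- 1-tridecene F1 is epoxidized with mCPBA to racemic 2-undecyloxirane F2.
- F2 is resolved by hydrolytic kinetic resolution with [N,N'-bis(3,5-di-tert-butylsalicylidene)cyclohexane-1,2-diaminato]cobalt acetate (trivalent cobalt; antipode that leaves the R epoxide) and 0.55 equiv of water, giving (R)-2-undecyloxirane F3.
- Bromide 4 undergoes bromine–lithium exchange with n-BuLi in THF at −78 °C to give (2,5-diisopropoxy-3-methoxyphenyl)lithium F4.
- F4 opens F3 at the terminal carbon in the presence of BF3·OEt2 at −78 °C. The stereocentre is not touched, so alcohol 11 results directly and steps 4 and 5 are bypassed.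

**Step 7.** Competing attack at C5, between the methoxy and isopropoxy groups, may be promoted by coordination of TiCl4 to the ether oxygens. Premature loss of an isopropyl group would change the directing pattern.

Fallback, from 12 back to the route at 14: bromination with NBS in MeCN at 0 °C, which needs no Lewis acid, should give (R)-1-(2-bromo-3,6-diisopropoxy-5-methoxyphenyl)tridecan-2-yl acetate F5, whose regiochemistry can be secured before the carbon is added. Palladium-catalysed reductive carbonylation of F5 (Pd(OAc)2, di(1-adamantyl)-n-butylphosphine, CO/H2, TMEDA, toluene, 100 °C), which tolerates the ester, then gives 14.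

**Step 8.** Possible failures are incomplete cleavage of the non-chelated C3 ether, loss of the C4 methyl group once a neighbouring boron aryloxide can chelate it, acetate cleavage or migration to the C3 oxygen, and air oxidation of the product during work-up.

Fallback, from 14 back to the route at 16: oxidative dealkylation with (NH4)2Ce(NO3)6 in aqueous MeCN at 0 °C converts the para-dialkoxy unit into the quinone (R)-1-(2-formyl-5-methoxy-3,6-dioxocyclohexa-1,4-dien-1-yl)tridecan-2-yl acetate F6, leaving the C4 methoxy group and the acetate. Immediate two-phase reduction with Na2S2O4 gives 16.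

**Step 1.** The electron-rich hydroquinone may oxidize to the quinone under alkaline peroxide or during isolation, and this would also compromise the double alkylation in step 2.

Fallback, from 1 back to the route at 4, never exposing a free hydroquinone:
- 1 is first alkylated (2-bromopropane, K2CO3, DMF) to 3-bromo-4-isopropoxy-5-methoxybenzaldehyde F7.
- Baeyer–Villiger oxidation with mCPBA in CH2Cl2 gives 3-bromo-4-isopropoxy-5-methoxyphenyl formate F8.
- Methanolysis (K2CO3, MeOH) gives 3-bromo-4-isopropoxy-5-methoxyphenol F9.
- A second isopropylation gives 4.

## Further compounds

F1 | step 4 | 1-tridecene | CCCCCCCCCCCC=C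
F2 | step 4 | racemic 2-undecyloxirane | CCCCCCCCCCCC1CO1
F3 | step 4 | (R)-2-undecyloxirane | CCCCCCCCCCC[C@@H]1CO1
F4 | step 4 | (2,5-diisopropoxy-3-methoxyphenyl)lithium | COc1cc(OC(C)C)cc([Li])c1OC(C)C
F5 | step 7 | (R)-1-(2-bromo-3,6-diisopropoxy-5-methoxyphenyl)tridecan-2-yl acetate | CCCCCCCCCCC[C@H](Cc1c(OC(C)C)c(OC)cc(OC(C)C)c1Br)OC(C)=O
F6 | step 8 | (R)-1-(2-formyl-5-methoxy-3,6-dioxocyclohexa-1,4-dien-1-yl)tridecan-2-yl acetate | CCCCCCCCCCC[C@H](CC1=C(C=O)C(=O)C=C(OC)C1=O)OC(C)=O
F7 | step 1 | 3-bromo-4-isopropoxy-5-methoxybenzaldehyde | COc1cc(C=O)cc(Br)c1OC(C)C
F8 | step 1 | 3-bromo-4-isopropoxy-5-methoxyphenyl formate | COc1cc(OC=O)cc(Br)c1OC(C)C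
F9 | step 1 | 3-bromo-4-isopropoxy-5-methoxyphenol | COc1cc(O)cc(Br)c1OC(C)C
A1 | alternative 1 | methyl 5-(benzyloxy)-2-hydroxy-4-oxo-6-[(R)-2-(tert-butyldimethylsilyloxy)tridecyl]cyclohex-1-ene-1-carboxylate | COC(=O)C1=C(O)CC(=O)[C@H](OCc2ccccc2)[C@H]1C[C@@H](CCCCCCCCCCC)O[Si](C)(C)C(C)(C)C
A2 | alternative 1 | (R)-3-(benzyloxy)-6-(tert-butyldimethylsilyloxy)heptadec-3-en-2-one | CC(=O)C(OCc1ccccc1)=CC[C@@H](CCCCCCCCCCC)O[Si](C)(C)C(C)(C)C
A3 | alternative 1 | dimethyl malonate | COC(=O)CC(=O)OC
A4 | alternative 2 | (R)-1-[3-(tert-butyldimethylsilyloxy)-2-formyl-6-hydroxy-5-methoxyphenyl]tridecan-2-yl acetate | CCCCCCCCCCC[C@H](Cc1c(O)c(OC)cc(O[Si](C)(C)C(C)(C)C)c1C=O)OC(C)=O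
A5 | alternative 2 | tert-butyl[(4-methoxyfuran-2-yl)oxy]dimethylsilane | COc1coc(O[Si](C)(C)C(C)(C)C)c1
A6 | alternative 2 | (R)-1-oxohexadec-2-yn-5-yl acetate | CCCCCCCCCCC[C@H](CC#CC=O)OC(C)=O
A7 | alternative 3 | 2-(diethoxymethyl)-5-methoxy-3-[(R)-2-(tert-butyldimethylsilyloxy)tridecyl]benzene-1,4-diol | CCCCCCCCCCC[C@H](Cc1c(O)c(OC)cc(O)c1C(OCC)OCC)O[Si](C)(C)C(C)(C)C
A8 | alternative 3 | 4-[(5R)-5-(tert-butyldimethylsilyloxy)-1,1-diethoxyhexadec-2-en-3-yl]-4-hydroxy-3-methoxycyclobut-2-en-1-one | O=C1C=C(OC)C1(O)C(C[C@@H](CCCCCCCCCCC)O[Si](C)(C)C(C)(C)C)=CC(OCC)OCC
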